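**Retrosynthetic overview**
- The C8 carbinol (R) comes from a catalyst-controlled transfer hydrogenation of the C8 ketone, which comes from Markovnikov hydration and oxidation of a C7=C8 alkene carried through the synthesis.
- Ring A (4-pyridone) comes from ammonia cyclocondensation of a 1,3,5-triketone (N1–C2 and N1–C8a bonds). The triketone comes from two Claisen acylations of a cyclohexenone: C4a–C4 with methyl methoxyacetate, then C3–C2 with an acetyl Weinreb amide.
- Ring B, (S)-5-(5-phenylpentyl)cyclohex-2-enone, comes from the key intermolecular Michael addition of tert-butyl acetoacetate to (E)-8-phenyloct-2-enal under chiral amine catalysis (C4a–C5 bond, sets C5), then aldol condensation (C7–C8) and decarboxylation.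
- The enal comes from Wittig homologation of 6-phenylhexanal, made from 6-phenylhexan-1-ol.
- Ring order: carbocycle B first, pyridone A second; C5 is set in the Michael step and C8 in the last step.

Assumption: the SMILES is read as the (5S,8R) isomer (C5 side chain and C8 hydroxyl cis) in the 4(1H)-pyridone tautomer; locants C2–C8a are those of the quinolinone, and the facial sense in step 3 is taken from the usual shielding model for diarylprolinol silyl ethers.

**Route**

Step 1
Reactants: 1 6-phenylhexan-1-ol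
Product: 2 6-phenylhexanal
Conditions: TEMPO (10 mol%), PhI(OAc)2 (1.1 equiv), CH2Cl2, rt
Reagents that add atoms: none
Why: TEMPO-catalysed alcohol oxidation with PhI(OAc)2 as terminal oxidant stops cleanly at the aldehyde for an unhindered primary alcohol and leaves the phenyl ring untouched.

Step 2
Reactants: 2 6-phenylhexanal; 3 (triphenylphosphoranylidene)acetaldehyde
Product: 4 (E)-8-phenyloct-2-enal
Conditions: toluene, 80 °C
Reagents that add atoms: none
Why: Wittig olefination with the stabilised formyl ylide adds the two-carbon enal unit with high E selectivity.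

Step 3
Reactants: 4 (E)-8-phenyloct-2-enal; 5 tert-butyl 3-oxobutanoate
Product: 9 (5S)-5-(5-phenylpentyl)cyclohex-2-en-1-one, via Michael adduct 6 (not isolated), via cyclohexenone tert-butyl ester 7 (not isolated), via keto acid 8 (not isolated)
Conditions: (R)-2-{bis[3,5-bis(trifluoromethyl)phenyl](trimethylsilyloxy)methyl}pyrrolidine (10 mol%), toluene, rt; then TsOH·H2O (20 mol%), 80 °C
Reagents that add atoms: none
Why: This is an organocatalytic asymmetric Michael addition under iminium activation followed by acid-mediated intramolecular aldol condensation and tert-butyl ester cleavage with decarboxylation, in which the bulky C2 group of the (R)-catalyst blocks one face of the E, s-trans iminium ion of 4 so that the keto ester adds to the Si face of C3 and the future C5 is set as S.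

Step 4
Reactants: 9 (5S)-5-(5-phenylpentyl)cyclohex-2-en-1-one; 10 methyl 2-methoxyacetate
Product: 11 (5S)-6-(2-methoxyacetyl)-5-(5-phenylpentyl)cyclohex-2-en-1-one (enolised 1,3-diketone)
Conditions: LiN(SiMe3)2 (2.2 equiv), THF, −78 °C; then 10, −78 → 0 °C; aq. HCl work-up
Reagents that add atoms: none
Why: In this crossed Claisen condensation the kinetic lithium enolate of the enone can form only at C6 because the other alpha carbon is sp2, it is acylated by the activated alpha-alkoxy ester, the acidic diketone is held as its enolate by the second equivalent of base, and the non-enolisable C5 centre is untouched.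

Step 5
Reactants: 11 (5S)-6-(2-methoxyacetyl)-5-(5-phenylpentyl)cyclohex-2-en-1-one; 12 N-methoxy-N-methylacetamide
Product: 13 (5S)-6-(2-methoxy-3-oxobutanoyl)-5-(5-phenylpentyl)cyclohex-2-en-1-one (tautomeric 1,3,5-triketone)
Conditions: LiN(i-Pr)2 (2.2 equiv), THF, −78 → −20 °C; then 12, −78 → 0 °C; aq. HCl work-up
Reagents that add atoms: none
Why: In this Claisen-type acylation of a beta-diketone dianion the second deprotonation can occur only at the methoxy-bearing CH2 because the ring alpha' position is blocked by the C2=C3 double bond, and the terminal carbanion attacks the Weinreb amide, whose chelated tetrahedral adduct prevents over-addition.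

Step 6
Reactants: 13 (5S)-6-(2-methoxy-3-oxobutanoyl)-5-(5-phenylpentyl)cyclohex-2-en-1-one
Product: 14 (5S)-3-methoxy-2-methyl-5-(5-phenylpentyl)-5,6-dihydroquinolin-4(1H)-one
Conditions: NH4OAc (10 equiv), EtOH, 80 °C, N2
Reagents that add atoms: ammonium acetate, CC(=O)[O-].[NH4+]
Why: In this triketone–ammonia cyclocondensation (4-pyridone synthesis) ammonia condenses with the two outer carbonyl groups and loss of two molecules of water is driven by formation of aromatic ring A, with the same product whichever carbonyl reacts first.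

Step 7
Reactants: 14 (5S)-3-methoxy-2-methyl-5-(5-phenylpentyl)-5,6-dihydroquinolin-4(1H)-one
Product: 15 8-hydroxy-3-methoxy-2-methyl-5-(5-phenylpentyl)-5,6,7,8-tetrahydroquinolin-4(1H)-one as the (5S,8RS) mixture of C8 epimers
Conditions: Mn(dpm)3 (10 mol%), PhSiH3 (2.5 equiv), O2 (1 atm), i-PrOH/CH2Cl2, 0 °C → rt
Reagents that add atoms: dioxygen, O=O
Why: In this Mukaiyama hydration by metal-hydride hydrogen atom transfer the hydrogen adds to C7 to give the ring-A-conjugated C8 radical, which is trapped by O2 and reduced to the alcohol, so oxygen goes to C8 only, while the uncontrolled C8 configuration is corrected in steps 8 and 9.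

Step 8
Reactants: 15 8-hydroxy-3-methoxy-2-methyl-5-(5-phenylpentyl)-5,6,7,8-tetrahydroquinolin-4(1H)-one (C8 epimers)
Product: 16 (5S)-3-methoxy-2-methyl-5-(5-phenylpentyl)-6,7-dihydroquinoline-4,8(1H,5H)-dione
Conditions: Dess–Martin periodinane (1.3 equiv), CH2Cl2, 0 °C → rt
Reagents that add atoms: none
Why: Dess–Martin oxidation converts both C8 epimers into the single ketone under neutral conditions that neither epimerise C5 nor touch the pyridone.

Step 9
Reactants: 16 (5S)-3-methoxy-2-methyl-5-(5-phenylpentyl)-6,7-dihydroquinoline-4,8(1H,5H)-dione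
Product: 17 (5S,8R)-8-hydroxy-3-methoxy-2-methyl-5-(5-phenylpentyl)-5,6,7,8-tetrahydroquinolin-4(1H)-one
Conditions: RuCl[(R,R)-TsDPEN](p-cymene) (2 mol%), HCO2H/Et3N (5:2), DMF, 30 °C
Reagents that add atoms: none
Why: In this Noyori asymmetric transfer hydrogenation the (R,R)-TsDPEN ruthenium hydride distinguishes the aryl-like ring-A flank from the CH2 flank of the C8 ketone as it does for 1-tetralone and gives the 8R alcohol cis to the C5 side chain, while the vinylogous-amide C4 carbonyl is inert.

**Compound list**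
1 | 6-phenylhexan-1-ol | OCCCCCCc1ccccc1 | starting material
2 | 6-phenylhexanal | O=CCCCCCc1ccccc1 | intermediate
3 | (triphenylphosphoranylidene)acetaldehyde | O=CC=P(c1ccccc1)(c1ccccc1)c1ccccc1 | starting material
4 | (E)-8-phenyloct-2-enal | O=C/C=C/CCCCCc1ccccc1 | intermediate
5 | tert-butyl 3-oxobutanoate | CC(=O)CC(=O)OC(C)(C)C | starting material
6 | tert-butyl (3S)-2-acetyl-5-oxo-3-(5-phenylpentyl)pentanoate (Michael adduct, C2 epimers) | CC(=O)C(C(=O)OC(C)(C)C)[C@@H](CCCCCc1ccccc1)CC=O | intermediate
7 | tert-butyl (6S)-2-oxo-6-(5-phenylpentyl)cyclohex-3-ene-1-carboxylate | CC(C)(C)OC(=O)C1C(=O)C=CC[C@@H]1CCCCCc1ccccc1 | intermediate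
8 | (6S)-2-oxo-6-(5-phenylpentyl)cyclohex-3-ene-1-carboxylic acid | OC(=O)C1C(=O)C=CC[C@@H]1CCCCCc1ccccc1 | intermediate
9 | (5S)-5-(5-phenylpentyl)cyclohex-2-en-1-one | O=C1C[C@@H](CCCCCc2ccccc2)CC=C1 | intermediate
10 | methyl 2-methoxyacetate | COCC(=O)OC | starting material
11 | (5S)-6-(2-methoxyacetyl)-5-(5-phenylpentyl)cyclohex-2-en-1-one | COCC(=O)C1C(=O)C=CC[C@@H]1CCCCCc1ccccc1 | intermediate
12 | N-methoxy-N-methylacetamide | CC(=O)N(C)OC | starting material
13 | (5S)-6-(2-methoxy-3-oxobutanoyl)-5-(5-phenylpentyl)cyclohex-2-en-1-one | CC(=O)C(OC)C(=O)C1C(=O)C=CC[C@@H]1CCCCCc1ccccc1 | intermediate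
14 | (5S)-3-methoxy-2-methyl-5-(5-phenylpentyl)-5,6-dihydroquinolin-4(1H)-one | COc1c(C)[nH]c2c(c1=O)[C@@H](CCCCCc1ccccc1)CC=C2 | intermediate
15 | (5S,8RS)-8-hydroxy-3-methoxy-2-methyl-5-(5-phenylpentyl)-5,6,7,8-tetrahydroquinolin-4(1H)-one (C8 epimers) | COc1c(C)[nH]c2c(c1=O)[C@@H](CCCCCc1ccccc1)CCC2O | intermediate
16 | (5S)-3-methoxy-2-methyl-5-(5-phenylpentyl)-6,7-dihydroquinoline-4,8(1H,5H)-dione | COc1c(C)[nH]c2c(c1=O)[C@@H](CCCCCc1ccccc1)CCC2=O | intermediate
17 | (5S,8R)-8-hydroxy-3-methoxy-2-methyl-5-(5-phenylpentyl)-5,6,7,8-tetrahydroquinolin-4(1H)-one | COc1c(C)[nH]c2c(c1=O)[C@@H](CCCCCc1ccccc1)CC[C@H]2O | target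

**Totals**
Total step count: 9. Longest linear sequence: 9 steps (1 → 17).

**Steps most likely to fail, with fallbacks**

Risk 1 is step 5: dianion formation or acetyl transfer may be low-yielding, since the Weinreb acetamide is enolisable and vinylogous deprotonation could compete. The fallback sets out from 9 and comes back at 13, bringing in the C2–C3–C4 unit pre-assembled and avoiding any dianion. Commercial methyl 2-methoxy-3-oxobutanoate is ketalised (ethylene glycol, TsOH, toluene, Dean–Stark) to methyl 2-methoxy-2-(2-methyl-1,3-dioxolan-2-yl)acetate F1. F1 is reduced (i-Bu2AlH, CH2Cl2, −78 °C) to 2-methoxy-2-(2-methyl-1,3-dioxolan-2-yl)acetaldehyde F2. The lithium enolate of 9 (LiN(i-Pr)2, THF, −78 °C) adds to F2 in an aldol reaction to give (5S)-6-[1-hydroxy-2-methoxy-2-(2-methyl-1,3-dioxolan-2-yl)ethyl]-5-(5-phenylpentyl)cyclohex-2-en-1-one F3. Dess–Martin oxidation gives (5S)-6-[2-methoxy-2-(2-methyl-1,3-dioxolan-2-yl)acetyl]-5-(5-phenylpentyl)cyclohex-2-en-1-one F4, and aqueous HCl in THF removes the dioxolane to give 13.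

Risk 2 is step 7: the radical hydration may give over-reduction or be slowed by the pyridone. The fallback sets out from 14 and comes back at 15 by an ionic route. N-Bromosuccinimide in THF/H2O at 0 °C forms the bromonium ion, which water opens at the ring-A-stabilised C8 to give (5S)-7-bromo-8-hydroxy-3-methoxy-2-methyl-5-(5-phenylpentyl)-5,6,7,8-tetrahydroquinolin-4(1H)-one F5. Radical debromination (Bu3SnH, AIBN, toluene, 80 °C) then gives 15.

Risk 3 is step 9: the ruthenium catalyst may be inhibited by the pyridone or give poor selectivity at C8. The fallback sets out from 15 and comes back at 17, leaving out steps 8 and 9. The C8 epimers of 15 are separated by chromatography; the cis epimer is 17 itself. The trans epimer (5S,8S)-8-hydroxy-3-methoxy-2-methyl-5-(5-phenylpentyl)-5,6,7,8-tetrahydroquinolin-4(1H)-one F6 is inverted by Mitsunobu reaction (4-nitrobenzoic acid, PPh3, DIAD, THF, 0 °C) to (5S,8R)-3-methoxy-2-methyl-4-oxo-5-(5-phenylpentyl)-1,4,5,6,7,8-hexahydroquinolin-8-yl 4-nitrobenzoate F7. Methanolysis of F7 (K2CO3, MeOH, rt) gives 17.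

**Further compounds**
F1 | step 5 | methyl 2-methoxy-2-(2-methyl-1,3-dioxolan-2-yl)acetate | COC(=O)C(OC)C1(C)OCCO1
F2 | step 5 | 2-methoxy-2-(2-methyl-1,3-dioxolan-2-yl)acetaldehyde | O=CC(OC)C1(C)OCCO1
F3 | step 5 | (5S)-6-[1-hydroxy-2-methoxy-2-(2-methyl-1,3-dioxolan-2-yl)ethyl]-5-(5-phenylpentyl)cyclohex-2-en-1-one | COC(C(O)C1C(=O)C=CC[C@@H]1CCCCCc1ccccc1)C1(C)OCCO1
F4 | step 5 | (5S)-6-[2-methoxy-2-(2-methyl-1,3-dioxolan-2-yl)acetyl]-5-(5-phenylpentyl)cyclohex-2-en-1-one | COC(C(=O)C1C(=O)C=CC[C@@H]1CCCCCc1ccccc1)C1(C)OCCO1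
F5 | step 7 | (5S)-7-bromo-8-hydroxy-3-methoxy-2-methyl-5-(5-phenylpentyl)-5,6,7,8-tetrahydroquinolin-4(1H)-one | COc1c(C)[nH]c2c(c1=O)[C@@H](CCCCCc1ccccc1)CC(Br)C2O
F6 | step 9 | (5S,8S)-8-hydroxy-3-methoxy-2-methyl-5-(5-phenylpentyl)-5,6,7,8-tetrahydroquinolin-4(1H)-one | COc1c(C)[nH]c2c(c1=O)[C@@H](CCCCCc1ccccc1)CC[C@@H]2O
F7 | step 9 | (5S,8R)-3-methoxy-2-methyl-4-oxo-5-(5-phenylpentyl)-1,4,5,6,7,8-hexahydroquinolin-8-yl 4-nitrobenzoate | COc1c(C)[nH]c2c(c1=O)[C@@H](CCCCCc1ccccc1)CC[C@H]2OC(=O)c1ccc(cc1)[N+](=O)[O-]
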